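## The problem

The target is a labdane-type diacid. Labdane numbering is used throughout: decalin C1–C10, side chain C11–C16, C17 on C8, C18 and C19 on C4, C20 on C10.

- Rings A and B are trans-fused. C4 is quaternary (α-methyl C18, β-carboxyl C19) and C10 is quaternary (β-methyl C20), with C19 and C20 1,3-diaxial.
- Ring B carries the C17 carboxyl on C8 and, on C9, a two-carbon tether to an α-substituted but-2-en-4-olide (C13–C16).
- Five contiguous stereocentres (C4, C5, C10, C9, C8) have to be set. The substituents on C8 and C9 are both equatorial, so C8 can be left to equilibration, and C9 and C10 can follow C5 through a chair-like closure of ring B.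
- C4 and C5 have no such help: the C19 carboxyl is axial. They must come from a stereospecific event that also fixes the absolute configuration.
- The butenolide does not tolerate base or nucleophiles (ring opening, double-bond migration, conjugate addition), so it has to be unmasked late.
- The C19 carboxyl is neopentyl and axial and cannot be saponified under conditions the butenolide survives; it must travel as an ester that acid removes.
- The enabling feature: C19 sits on C4 next to C5–H. With an alkene at C1=C10 the acid is γ,δ-unsaturated (C19–C4–C5–C10=C1), the retron of an ester-enolate Claisen rearrangement. Because C1 and C4 are 1,4-related in ring A, the allylic ester C19–O–C1 is a six-membered lactone, so ring A can be made by ring contraction.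

## Retrosynthesis

**Unmasking (30 ⇒ 29 ⇒ 27).** The C19 acid of 30 is released last from tert-butyl ester 29 by acid, which needs no base near the butenolide and does not depend on the hindrance at C4. The C13=C14 alkene of 29 is traced to the saturated α-phenylsulfanyl lactone 27 through sulfoxide 28 and syn-elimination. Against alkylating a preformed butenolide or a late aldol, the sulfanyl lactone has no α-hydrogen and stands base and radical conditions.

**C8 and C17 (27 ⇒ 24).** The C17 acid comes from a methyl ester, and C8 is set by equilibration to the all-equatorial ester 25, then saponified through the ring-opened salt 26. This removes any need to control the protonation at C8 kinetically; the precursor 24 may be a C8 mixture.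

**Ring B (24 ⇒ 23).** The C9–C10 bond is cut. The forward reaction is a hydrogen-atom-transfer-initiated radical cyclization: H is delivered to C1 of the C1=C10 alkene, and the tertiary C10 radical adds to C9 of a (Z)-2-alkyl enoate. A cationic closure was set aside because it needs an electron-rich C8=C9 alkene, loses the C17 oxidation level, and would let the C19 carboxyl trap the C10 cation. Closures at C7–C8 or C8–C9 do not create the quaternary C10. The precursor 23 is monocyclic with only C4 and C5 as ring stereocentres. The forward step must give trans fusion and equatorial C11 through a chair.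

**Side chain (23 ⇒ 17 + 22; 17 ⇒ 15 + 16; 22 ⇒ 20 + 21; 20 ⇒ 18 + 19).** The C8=C9 alkene is cut by a (Z)-selective Horner–Wadsworth–Emmons reaction between phosphonate 17 and aldehyde 22. C7–C8 is cut by alkylation of phosphonoacetate 16 with iodide 15. C12–C13 is cut by Michael addition of sulfanyl lactone 20 to acrolein 21; 20 comes from bromolactone 18 and thiophenol 19. Bringing the masked butenolide in with the aldehyde saves a late desilylation–iodination–alkylation sequence.

**Functional-group changes (15 ⇒ 14 ⇒ 13 ⇒ 12).** The iodide comes from the silyl ether of acid 12 after tert-butyl esterification. The tert-butyl ester is chosen so that neither the C7 alkoxide nor later bases can attack C19.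

**Key cut (12 ⇒ 9).** The C4–C5 bond is cut and O–C1 re-formed: acid 12 is the [3,3] product of the silyl ketene acetal 10 (via silyl ester 11) of lactone 9. Against an intermolecular Diels–Alder route to ring A, this makes C4 and C5 stereospecifically from one carbinol centre and puts C19 in at the acid level. The precursor has one controlling stereocentre and no quaternary carbon. The forward step asks only that the enforced boat be reachable.

**Lactone (9 ⇒ 8 ⇒ 7 ⇒ 5 + 6; 5 ⇒ 3 + 4; 3 ⇒ 1 + 2).** Lactone 9 comes from conjugate reduction of unsaturated lactone 8, made by ring-closing metathesis of methacrylate 7. Ester 7 comes from alcohol 5 and methacryloyl chloride 6. Alcohol 5 comes from catalytic asymmetric allylboration of enal 3 with boronate 4, and 3 from Wittig reaction of aldehyde 1 with ylide 2. Each cut removes one ring or one C–C bond, and the sequence ends in four commercial compounds.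

## Roads not taken

**Alternative 1:** Ring A is cut at C1–C10 and C4–C5.
- Forward step: a chiral-Lewis-acid-catalysed [4+2] cycloaddition between the trisubstituted enal A1 (its C5=C10 alkene is the dienophile, its formyl carbon is C9, and its chain holds C6–C8 and C17) and the 1-amino-3-siloxy diene A2. Acid work-up gives the 4,4-disubstituted cyclohexenone A3.
- Merits: one catalytic step sets C5 and the quaternary C10, with the C9 aldehyde and the C8 ester chain placed for an aldol-type closure of ring B. C10, which the chosen plan sets only in its riskiest late step, is secured at the outset.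
- Weak points: A1 is a β-alkyl-α-methyl enal, a far poorer dienophile than the α-substituted acroleins for which such cycloadditions are established. A3 has no substituent at C4 and carries a C3 oxygen and a C1=C2 alkene that the target lacks. C18 and C19 must be added by two enolate reactions next to the ketone with control at C4, then the ring deoxygenated and saturated. Ring B closure would give a C8=C9 enoate whose reduction has to set C9.
- Comparison: this road is better at C10 and worse at C4 and in redox economy. The chosen plan sets against it that C4 and C5 arise together, with C19 at the right oxidation level and nothing to remove.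

**Alternative 2:** Both rings are cut at C5–C10 and C8–C9.
- Forward step: a Lewis-acid-promoted intramolecular cycloaddition of the acyclic triene A4, in which the C9=C10 enal adds across the C5–C8 diene and the C1–C4 tether closes ring A. It gives the trans-fused octalin aldehyde A5.
- Merits: two rings, the quaternary C10 and the C5/C9 stereocentres form in one step. In ring construction this is shorter than the chosen plan.
- Weak points: the quaternary C4 must already exist in an open chain and must steer the facial course across a flexible three-carbon tether. The dienophile is a β,β-disubstituted enal and the diene terminus C5 is neopentyl, so reactivity is low. The diene geometry puts C8 in the wrong configuration, which can be corrected only after C17 has been oxidized. C6=C7 has to be saturated, and C11 arrives as an aldehyde that needs one-carbon homologation before the butenolide can be attached.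
- Comparison: the chosen plan sets against the shorter ring construction that its absolute configuration is created where it is easy (a cyclic [3,3] shift) and that C8 is simply thermodynamic.

**Alternative 3:** Ring A is cut at C3–C4 and C5–C10.
- Forward step: a thermal intramolecular cycloaddition of triene A6, whose (Z)-enoate C4=C5 adds to the C10–C1–C2–C3 diene while the tether closes ring B. It gives octalin A7.
- Merits: A7 has all five stereocentres, both quaternary carbons and both carboxyls at the right oxidation level. Only alkene saturation, butenolide attachment and deprotection remain. If the cycloaddition worked, this would be the shortest and most convergent route and would beat the chosen plan on step count.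
- Weak points: both new bonds end at carbons that become quaternary, and the dienophile is a trisubstituted, weakly activated enoate. The forcing temperatures invite (Z)/(E) leakage of the enoate and hydrogen shifts in the diene. C4 depends on an endo/exo preference that the substrate hardly biases. The anti C8/C9 pair and a geometrically pure trisubstituted diene must first be built in an open chain.
- Comparison: the chosen plan sets against it that each centre is dictated by geometry (a ring-fixed ketene acetal, a chair radical closure, an equilibration) rather than by one demanding cycloaddition.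

Key step: step 6

Remark on the chemistry: lactone 9 is used as both C3 epimers, and the sulfur-bearing carbon C13 of 22–28 is carried as both configurations, because each of these centres becomes trigonal later (steps 6 and 16). The sense of induction in step 2 is assumed to follow that known for aryl and alkenyl aldehydes.

## Route

Step 1
Reactants: 1 3-(tert-butyldimethylsilyloxy)propanal; 2 2-(triphenylphosphoranylidene)propanal
Product: 3 (2E)-5-(tert-butyldimethylsilyloxy)-2-methylpent-2-enal
Conditions: PhMe, 90 °C
Reagents that add atoms: none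
Why: Wittig olefination with a formyl-stabilized ylide, which gives the (E)-2-methyl enal; the conjugated product is less electrophilic than 1 and does not react further. This geometry later decides C5.

Step 2
Reactants: 3 (2E)-5-(tert-butyldimethylsilyloxy)-2-methylpent-2-enal; 4 allylboronic acid pinacol ester
Product: 5 (4R,5E)-8-(tert-butyldimethylsilyloxy)-5-methylocta-1,5-dien-4-ol
Conditions: (R)-TRIP [(R)-3,3'-bis(2,4,6-triisopropylphenyl)-1,1'-binaphthyl-2,2'-diyl hydrogen phosphate] (5 mol%), PhMe, −30 °C; aqueous work-up
Reagents that add atoms: none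
Why: Chiral-phosphoric-acid-catalysed asymmetric allylboration through a closed chair transition state; the (R)-catalyst should add allyl to the Re face of the conjugated aldehyde and set C1 as (R). This one centre later fixes the absolute configuration of C4 and C5; the sense would be checked by Mosher ester analysis.

Step 3
Reactants: 5 (4R,5E)-8-(tert-butyldimethylsilyloxy)-5-methylocta-1,5-dien-4-ol; 6 methacryloyl chloride
Product: 7 (4R,5E)-8-(tert-butyldimethylsilyloxy)-5-methylocta-1,5-dien-4-yl 2-methylprop-2-enoate
Conditions: Et3N, DMAP (cat.), CH2Cl2, 0 °C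
Reagents that add atoms: none
Why: O-Acylation of a secondary allylic alcohol by an acid chloride under nucleophilic catalysis; no stereocentre is touched.

Step 4
Reactants: 7 (4R,5E)-8-(tert-butyldimethylsilyloxy)-5-methylocta-1,5-dien-4-yl 2-methylprop-2-enoate
Product: 8 (6R)-6-[(2E)-5-(tert-butyldimethylsilyloxy)pent-2-en-2-yl]-3-methyl-5,6-dihydro-2H-pyran-2-one
Conditions: second-generation Grubbs catalyst (5 mol%), CH2Cl2, 40 °C
Reagents that add atoms: none
Why: Ring-closing metathesis; the catalyst loads on the monosubstituted alkene and closes the six-membered ring onto the methacrylate, a standard route to 3-methyl-5,6-dihydropyran-2-ones. The trisubstituted C10=C5 alkene cannot close a reasonable ring and stays.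

Step 5
Reactants: 8 (6R)-6-[(2E)-5-(tert-butyldimethylsilyloxy)pent-2-en-2-yl]-3-methyl-5,6-dihydro-2H-pyran-2-one
Product: 9 (3RS,6R)-6-[(2E)-5-(tert-butyldimethylsilyloxy)pent-2-en-2-yl]-3-methyloxan-2-one
Conditions: Cu(OAc)2·H2O (3 mol%), 1,2-bis(diphenylphosphino)benzene (3 mol%), (EtO)2MeSiH, t-BuOH, PhMe, rt
Reagents that add atoms: none
Why: Copper hydride conjugate reduction: hydride adds only to the β-carbon of the activated alkene, so the isolated trisubstituted alkene and the allylic C–O bond are left alone. C3 forms as both epimers, which is immaterial because it becomes the trigonal C4 of the ketene acetal.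

Step 6
Reactants: 9 (3RS,6R)-6-[(2E)-5-(tert-butyldimethylsilyloxy)pent-2-en-2-yl]-3-methyloxan-2-one
Product: 12 (1S,2R)-2-[2-(tert-butyldimethylsilyloxy)ethyl]-1,3-dimethylcyclohex-3-ene-1-carboxylic acid, via cyclic trimethylsilyl ketene acetal 10 (not isolated), via trimethylsilyl ester 11 (not isolated)
Conditions: LiN(i-Pr)2, THF, −78 °C; Me3SiCl, Et3N, −78 °C to rt; PhMe, 105 °C; then H2O, THF, pH 4 buffer
Reagents that add atoms: none
Why: Ester-enolate (Ireland–Claisen) rearrangement in its lactone ring-contraction form, a known reaction of 6-alkenyl oxan-2-ones. Deprotonation at the only α-position and O-silylation give ketene acetal 10, whose geometry is fixed by the ring (C3 cis to the ring oxygen, C18 outside). On heating, C4 bonds to C5 while O–C1 breaks in a concerted suprafacial [3,3] shift; because C2–C3 and C19–O both bridge C1 and C4, only a boat transition state (a 2-oxabicyclo[2.2.2]octene-like array) is possible, and ring A closes by this sigmatropic ring contraction, the lactone oxygen leaving the ring as the C19 silyl ester 11. C5 is controlled by the (E)-alkene, which holds C6 on the outer position so that it ends cis to C19; C4 is controlled by the ring-fixed enol geometry, which puts C18 trans to C6. The (R) configuration of C1 decides which face of C10=C5 is attacked and is thereby passed on to C4 (S) and C5 (R) before C1 becomes trigonal. The step needs O- rather than C-silylation (secured by the Me3SiCl/Et3N quench of a lactone enolate) and a geometrically pure alkene (secured in step 1); chair and regiochemical alternatives do not exist for this substrate. Mild hydrolysis cleaves the silyl ester but not the primary silyl ether.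

Step 7
Reactants: 12 (1S,2R)-2-[2-(tert-butyldimethylsilyloxy)ethyl]-1,3-dimethylcyclohex-3-ene-1-carboxylic acid
Product: 13 tert-butyl (1S,2R)-2-[2-(tert-butyldimethylsilyloxy)ethyl]-1,3-dimethylcyclohex-3-ene-1-carboxylate
Conditions: Me2NCH(Ot-Bu)2, PhMe, 80 °C
Reagents that add atoms: N,N-dimethylformamide di-tert-butyl acetal, CN(C)C(OC(C)(C)C)OC(C)(C)C
Why: Carboxylate O-alkylation by the tert-butyl donor formed from the amide acetal; the nucleophile is the carboxylate oxygen, not the hindered carbonyl carbon, so the neopentyl acid esterifies readily. The neutral conditions spare the silyl ether and the alkene.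

Step 8
Reactants: 13 tert-butyl (1S,2R)-2-[2-(tert-butyldimethylsilyloxy)ethyl]-1,3-dimethylcyclohex-3-ene-1-carboxylate
Product: 14 tert-butyl (1S,2R)-2-(2-hydroxyethyl)-1,3-dimethylcyclohex-3-ene-1-carboxylate
Conditions: Bu4NF, AcOH, THF, 0 °C to rt
Reagents that add atoms: none
Why: Fluoride cleavage of a primary silyl ether; the acetic acid buffer and the bulk of the tert-butyl ester should prevent lactonization of the δ-hydroxy ester onto C19.

Step 9
Reactants: 14 tert-butyl (1S,2R)-2-(2-hydroxyethyl)-1,3-dimethylcyclohex-3-ene-1-carboxylate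
Product: 15 tert-butyl (1S,2R)-2-(2-iodoethyl)-1,3-dimethylcyclohex-3-ene-1-carboxylate
Conditions: I2, PPh3, imidazole, CH2Cl2, 0 °C
Reagents that add atoms: iodine, II
Why: Appel-type iodination of a primary alcohol through the alkoxyphosphonium ion (SN2 at C7); the ester and the alkene are inert.

Step 10
Reactants: 15 tert-butyl (1S,2R)-2-(2-iodoethyl)-1,3-dimethylcyclohex-3-ene-1-carboxylate; 16 methyl bis(2,2,2-trifluoroethyl)phosphonoacetate
Product: 17 methyl 2-[bis(2,2,2-trifluoroethoxy)phosphoryl]-4-[(1R,6S)-6-(tert-butoxycarbonyl)-2,6-dimethylcyclohex-2-en-1-yl]butanoate (both epimers at the phosphorus-bearing carbon)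
Conditions: NaH, DMF, 0 °C; then 15, 50 °C (16 in excess)
Reagents that add atoms: none
Why: C-Alkylation of the sodium salt of a phosphonoacetate with a primary iodide forms C7–C8; an excess of 16 suppresses dialkylation. The new centre is lost in step 13.

Step 11
Reactants: 18 3-bromooxolan-2-one (α-bromo-γ-butyrolactone); 19 thiophenol
Product: 20 3-(phenylsulfanyl)oxolan-2-one
Conditions: Et3N, CH2Cl2, 0 °C to rt
Reagents that add atoms: none
Why: SN2 displacement of an α-bromo lactone by thiolate.

Step 12
Reactants: 20 3-(phenylsulfanyl)oxolan-2-one; 21 acrolein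
Product: 22 3-[(3RS)-2-oxo-3-(phenylsulfanyl)oxolan-3-yl]propanal
Conditions: DBU (10 mol%), MeCN, 0 °C
Reagents that add atoms: none
Why: Base-catalysed Michael addition of an α-sulfanyl lactone, a soft and fairly acidic carbon acid, to acrolein forms C12–C13. The quaternary C13 is racemic, which is immaterial because it becomes trigonal in step 16.

Step 13
Reactants: 17 methyl 2-[bis(2,2,2-trifluoroethoxy)phosphoryl]-4-[(1R,6S)-6-(tert-butoxycarbonyl)-2,6-dimethylcyclohex-2-en-1-yl]butanoate; 22 3-[(3RS)-2-oxo-3-(phenylsulfanyl)oxolan-3-yl]propanal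
Product: 23 methyl (2Z)-2-{2-[(1R,6S)-6-(tert-butoxycarbonyl)-2,6-dimethylcyclohex-2-en-1-yl]ethyl}-5-[(3RS)-2-oxo-3-(phenylsulfanyl)oxolan-3-yl]pent-2-enoate
Conditions: KN(SiMe3)2, 18-crown-6, THF, −78 °C
Reagents that add atoms: none
Why: Still–Gennari variant of the Horner–Wadsworth–Emmons olefination; the electron-poor phosphonate under dissociating conditions eliminates from the kinetic adduct and gives the (Z)-trisubstituted enoate, with C11 cis to the ester. This is the geometry that makes C11 equatorial in step 14.

Step 14
Reactants: 23 methyl (2Z)-2-{2-[(1R,6S)-6-(tert-butoxycarbonyl)-2,6-dimethylcyclohex-2-en-1-yl]ethyl}-5-[(3RS)-2-oxo-3-(phenylsulfanyl)oxolan-3-yl]pent-2-enoate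
Product: 24 1-tert-butyl 6-methyl (1S,4aR,5S,6RS,8aR)-1,4a-dimethyl-5-{2-[(3RS)-2-oxo-3-(phenylsulfanyl)oxolan-3-yl]ethyl}decahydronaphthalene-1,6-dicarboxylate
Conditions: Fe(acac)3 (30 mol%), PhSiH3, EtOH/(CH2OH)2, 60 °C
Reagents that add atoms: none
Why: Hydrogen-atom-transfer-initiated radical conjugate (Giese-type) cyclization: the iron hydride formed from Fe(acac)3 and PhSiH3 gives H to C1, the tertiary C10 radical adds 6-endo to the enoate β-carbon C9, and the C8 radical is reduced and protonated. A chair-like closure with the C5 chain equatorial should give the trans fusion (C20 β); because C11 is trans to C7 on the (Z)-enoate it ends equatorial (C9–H α), as in the second ring closure of radical polyene cyclizations. C8 is left for step 15.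

Step 15
Reactants: 24 1-tert-butyl 6-methyl (1S,4aR,5S,6RS,8aR)-1,4a-dimethyl-5-{2-[(3RS)-2-oxo-3-(phenylsulfanyl)oxolan-3-yl]ethyl}decahydronaphthalene-1,6-dicarboxylate
Product: 27 1-tert-butyl hydrogen (1S,4aR,5S,6R,8aR)-1,4a-dimethyl-5-{2-[(3RS)-2-oxo-3-(phenylsulfanyl)oxolan-3-yl]ethyl}decahydronaphthalene-1,6-dicarboxylate, via equatorial C8 methyl ester 25 (not isolated), via ring-opened dilithium dicarboxylate 26 (not isolated)
Conditions: NaOMe (0.3 equiv), MeOH, 50 °C; then LiOH·H2O, THF/H2O, 50 °C; then 1 M HCl to pH 2
Reagents that add atoms: lithium hydroxide, [Li+].[OH-]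
Why: Base equilibration α to the ester, then saponification: with C11 equatorial and the β-axial site on C8 1,3-diaxial to C20, the α (equatorial) ester should dominate. Hydroxide then cleaves the secondary methyl ester but not the hindered tert-butyl ester. The sulfanyl lactone has no α-hydrogen; it opens under base and re-closes on acidification.

Step 16
Reactants: 27 1-tert-butyl hydrogen (1S,4aR,5S,6R,8aR)-1,4a-dimethyl-5-{2-[(3RS)-2-oxo-3-(phenylsulfanyl)oxolan-3-yl]ethyl}decahydronaphthalene-1,6-dicarboxylate
Product: 29 1-tert-butyl hydrogen (1S,4aR,5S,6R,8aR)-1,4a-dimethyl-5-[2-(2-oxo-2,5-dihydrofuran-3-yl)ethyl]decahydronaphthalene-1,6-dicarboxylate, via sulfoxide 28 (not isolated)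
Conditions: m-CPBA (1.0 equiv), CH2Cl2, −78 °C; then PhMe, pyridine (cat.), 110 °C
Reagents that add atoms: none
Why: Sulfide oxidation and thermal syn-elimination of benzenesulfenic acid, the standard way to unveil α-alkyl butenolides from α-sulfanyl γ-lactones. Elimination into the ring (towards C14) gives the endocyclic conjugated alkene; no other oxidizable group remains in 27.

Step 17
Reactants: 29 1-tert-butyl hydrogen (1S,4aR,5S,6R,8aR)-1,4a-dimethyl-5-[2-(2-oxo-2,5-dihydrofuran-3-yl)ethyl]decahydronaphthalene-1,6-dicarboxylate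
Product: 30 (1S,4aR,5S,6R,8aR)-1,4a-dimethyl-5-[2-(2-oxo-2,5-dihydrofuran-3-yl)ethyl]decahydronaphthalene-1,6-dicarboxylic acid
Conditions: CF3CO2H, CH2Cl2, 0 °C to rt
Reagents that add atoms: none
Why: Acidolysis of the tert-butyl ester by alkyl–oxygen cleavage, which does not depend on the hindrance at C19 and harms neither the butenolide nor any stereocentre.

## Compound list

1 | 3-(tert-butyldimethylsilyloxy)propanal | O=CCCO[Si](C)(C)C(C)(C)C | starting material
2 | 2-(triphenylphosphoranylidene)propanal | CC(C=O)=P(c1ccccc1)(c1ccccc1)c1ccccc1 | starting material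
3 | (2E)-5-(tert-butyldimethylsilyloxy)-2-methylpent-2-enal | O=C/C(C)=C/CCO[Si](C)(C)C(C)(C)C | intermediate
4 | allylboronic acid pinacol ester | C=CCB1OC(C)(C)C(C)(C)O1 | starting material
5 | (4R,5E)-8-(tert-butyldimethylsilyloxy)-5-methylocta-1,5-dien-4-ol | C=CC[C@@H](O)/C(C)=C/CCO[Si](C)(C)C(C)(C)C | intermediate
6 | methacryloyl chloride | CC(=C)C(Cl)=O | starting material
7 | (4R,5E)-8-(tert-butyldimethylsilyloxy)-5-methylocta-1,5-dien-4-yl 2-methylprop-2-enoate | C=CC[C@@H](OC(=O)C(C)=C)/C(C)=C/CCO[Si](C)(C)C(C)(C)C | intermediate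
8 | (6R)-6-[(2E)-5-(tert-butyldimethylsilyloxy)pent-2-en-2-yl]-3-methyl-5,6-dihydro-2H-pyran-2-one | CC1=CC[C@@H](OC1=O)/C(C)=C/CCO[Si](C)(C)C(C)(C)C | intermediate
9 | (3RS,6R)-6-[(2E)-5-(tert-butyldimethylsilyloxy)pent-2-en-2-yl]-3-methyloxan-2-one (both C3 epimers) | CC1CC[C@@H](OC1=O)/C(C)=C/CCO[Si](C)(C)C(C)(C)C | intermediate
10 | (2R)-2-[(2E)-5-(tert-butyldimethylsilyloxy)pent-2-en-2-yl]-5-methyl-6-(trimethylsilyloxy)-3,4-dihydro-2H-pyran | CC1=C(O[Si](C)(C)C)O[C@H](CC1)/C(C)=C/CCO[Si](C)(C)C(C)(C)C | intermediate (not isolated)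
11 | trimethylsilyl (1S,2R)-2-[2-(tert-butyldimethylsilyloxy)ethyl]-1,3-dimethylcyclohex-3-ene-1-carboxylate | CC1=CCC[C@](C)(C(=O)O[Si](C)(C)C)[C@@H]1CCO[Si](C)(C)C(C)(C)C | intermediate (not isolated)
12 | (1S,2R)-2-[2-(tert-butyldimethylsilyloxy)ethyl]-1,3-dimethylcyclohex-3-ene-1-carboxylic acid | CC1=CCC[C@](C)(C(=O)O)[C@@H]1CCO[Si](C)(C)C(C)(C)C | intermediate
13 | tert-butyl (1S,2R)-2-[2-(tert-butyldimethylsilyloxy)ethyl]-1,3-dimethylcyclohex-3-ene-1-carboxylate | CC1=CCC[C@](C)(C(=O)OC(C)(C)C)[C@@H]1CCO[Si](C)(C)C(C)(C)C | intermediate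
14 | tert-butyl (1S,2R)-2-(2-hydroxyethyl)-1,3-dimethylcyclohex-3-ene-1-carboxylate | CC1=CCC[C@](C)(C(=O)OC(C)(C)C)[C@@H]1CCO | intermediate
15 | tert-butyl (1S,2R)-2-(2-iodoethyl)-1,3-dimethylcyclohex-3-ene-1-carboxylate | CC1=CCC[C@](C)(C(=O)OC(C)(C)C)[C@@H]1CCI | intermediate
16 | methyl bis(2,2,2-trifluoroethyl)phosphonoacetate | COC(=O)CP(=O)(OCC(F)(F)F)OCC(F)(F)F | starting material
17 | methyl 2-[bis(2,2,2-trifluoroethoxy)phosphoryl]-4-[(1R,6S)-6-(tert-butoxycarbonyl)-2,6-dimethylcyclohex-2-en-1-yl]butanoate (both epimers at C2 of the butanoate) | CC1=CCC[C@](C)(C(=O)OC(C)(C)C)[C@@H]1CCC(C(=O)OC)P(=O)(OCC(F)(F)F)OCC(F)(F)F | intermediate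
18 | 3-bromooxolan-2-one | O=C1OCCC1Br | starting material
19 | thiophenol | Sc1ccccc1 | starting material
20 | 3-(phenylsulfanyl)oxolan-2-one (racemic) | O=C1OCCC1Sc1ccccc1 | intermediate
21 | acrolein | C=CC=O | starting material
22 | 3-[(3RS)-2-oxo-3-(phenylsulfanyl)oxolan-3-yl]propanal | O=CCCC1(Sc2ccccc2)CCOC1=O | intermediate
23 | methyl (2Z)-2-{2-[(1R,6S)-6-(tert-butoxycarbonyl)-2,6-dimethylcyclohex-2-en-1-yl]ethyl}-5-[(3RS)-2-oxo-3-(phenylsulfanyl)oxolan-3-yl]pent-2-enoate | CC1=CCC[C@](C)(C(=O)OC(C)(C)C)[C@@H]1CC/C(C(=O)OC)=C/CCC1(Sc2ccccc2)CCOC1=O | intermediate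
24 | 1-tert-butyl 6-methyl (1S,4aR,5S,6RS,8aR)-1,4a-dimethyl-5-{2-[(3RS)-2-oxo-3-(phenylsulfanyl)oxolan-3-yl]ethyl}decahydronaphthalene-1,6-dicarboxylate (C8 epimers) | C[C@]12CCC[C@](C)(C(=O)OC(C)(C)C)[C@@H]1CCC(C(=O)OC)[C@@H]2CCC1(Sc2ccccc2)CCOC1=O | intermediate
25 | 1-tert-butyl 6-methyl (1S,4aR,5S,6R,8aR)-1,4a-dimethyl-5-{2-[(3RS)-2-oxo-3-(phenylsulfanyl)oxolan-3-yl]ethyl}decahydronaphthalene-1,6-dicarboxylate | C[C@]12CCC[C@](C)(C(=O)OC(C)(C)C)[C@@H]1CC[C@@H](C(=O)OC)[C@@H]2CCC1(Sc2ccccc2)CCOC1=O | intermediate (not isolated)
26 | dilithium (1S,4aR,5S,6R,8aR)-1-(tert-butoxycarbonyl)-5-[3-carboxylato-5-hydroxy-3-(phenylsulfanyl)pentyl]-1,4a-dimethyldecahydronaphthalene-6-carboxylate | C[C@]12CCC[C@](C)(C(=O)OC(C)(C)C)[C@@H]1CC[C@@H](C(=O)[O-])[C@@H]2CCC(CCO)(Sc1ccccc1)C(=O)[O-].[Li+].[Li+] | intermediate (not isolated)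
27 | 1-tert-butyl hydrogen (1S,4aR,5S,6R,8aR)-1,4a-dimethyl-5-{2-[(3RS)-2-oxo-3-(phenylsulfanyl)oxolan-3-yl]ethyl}decahydronaphthalene-1,6-dicarboxylate | C[C@]12CCC[C@](C)(C(=O)OC(C)(C)C)[C@@H]1CC[C@@H](C(=O)O)[C@@H]2CCC1(Sc2ccccc2)CCOC1=O | intermediate
28 | 1-tert-butyl hydrogen (1S,4aR,5S,6R,8aR)-1,4a-dimethyl-5-{2-[2-oxo-3-(phenylsulfinyl)oxolan-3-yl]ethyl}decahydronaphthalene-1,6-dicarboxylate | C[C@]12CCC[C@](C)(C(=O)OC(C)(C)C)[C@@H]1CC[C@@H](C(=O)O)[C@@H]2CCC1(S(=O)c2ccccc2)CCOC1=O | intermediate (not isolated)
29 | 1-tert-butyl hydrogen (1S,4aR,5S,6R,8aR)-1,4a-dimethyl-5-[2-(2-oxo-2,5-dihydrofuran-3-yl)ethyl]decahydronaphthalene-1,6-dicarboxylate | C[C@]12CCC[C@](C)(C(=O)OC(C)(C)C)[C@@H]1CC[C@@H](C(=O)O)[C@@H]2CCC1=CCOC1=O | intermediate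
30 | (1S,4aR,5S,6R,8aR)-1,4a-dimethyl-5-[2-(2-oxo-2,5-dihydrofuran-3-yl)ethyl]decahydronaphthalene-1,6-dicarboxylic acid | C[C@]12CCC[C@](C)(C(=O)O)[C@@H]1CC[C@@H](C(=O)O)[C@@H]2CCC1=CCOC1=O | target

## Step count and risks

Total: 17 steps. Longest linear sequence: 15 steps (steps 1–10 and 13–17); steps 11 and 12 are the side branch to 22.

**Step 6 (key step).** The most likely failure is a slow rearrangement: in the enforced boat the C20 methyl eclipses the silyloxy group, so hydrolysis, C-silylation or decomposition of 10 may outrun the [3,3] shift. The fallback replaces the boat by an open-chain chair rearrangement and closes ring A afterwards; it sets out from 3 and comes back at 12. Allylboration of 3 with the enantiomeric (S)-catalyst would give (4S,5E)-8-(tert-butyldimethylsilyloxy)-5-methylocta-1,5-dien-4-ol F1. The opposite carbinol configuration is needed because in a chair the allyl group sits equatorial and the other alkene face is used. Esterification with 2-methylhex-5-enoic acid (DCC, DMAP) would give ester F2. Enolization with a chiral lithium amide base, which is the known way to fix the geometry of α,α-disubstituted ester enolates, and silylation would give the ketene acetal F3 with the butenyl chain cis to the silyloxy group. Its chair Ireland–Claisen shift would give the silyl ester F4, hydrolysed to the open-chain acid F5 with C4 and C5 as in 12. Ring-closing metathesis of F5 with second-generation Grubbs catalyst would form C1=C10 with loss of the allyl terminus and deliver 12.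

**Step 14.** The most likely failure is side reaction of the aryl sulfide (phenylsulfanyl transfer from C13 to the C8 radical, binding to iron), together with leakage in the ring-fusion selectivity that is hard to read on a mixture of C13 epimers. The fallback attaches the sulfanyl lactone after ring B is closed; it sets out from 17 (with 1) and comes back at 25.
- Olefination of 17 with aldehyde 1 under the conditions of step 13 would give the (Z)-enoate silyl ether F6.
- The cyclization of step 14 would give decalin F7 as C8 epimers, and NaOMe/MeOH the equatorial ester F8.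
- Desilylation with HF·pyridine (acidic, so that the δ-hydroxy ester does not lactonize onto C17) would give alcohol F9, and I2/PPh3/imidazole the iodide F10.
- Alkylation of the lithium enolate of 20 (LiN(SiMe3)2, THF/DMPU) with F10 gives 25, which is saponified as in the second stage of step 15.

**Step 13.** The most likely failure is erosion of (Z)-selectivity with the α-branched phosphonate, compounded by modest efficiency of the alkylation in step 10. The fallback makes the C7–C8 bond by cross-coupling instead; it sets out from 15 (with 16 and 22) and comes back at 23. Bromination of 16 would give methyl bromo[bis(2,2,2-trifluoroethoxy)phosphoryl]acetate F11. Its olefination with 22 is of a type known to favour the (E)-2-bromo enoate, here methyl (2E)-2-bromo-5-[2-oxo-3-(phenylsulfanyl)oxolan-3-yl]pent-2-enoate F12, with C11 cis to the ester. Zinc insertion into 15 would give the alkylzinc iodide F13, and Negishi coupling of F13 with F12 (Pd(PPh3)4, THF) proceeds with retention to 23.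

**Step 12.** The most likely failure is oligomerization of acrolein and aldol self-condensation of the product under the basic catalyst. The fallback replaces the conjugate addition by an enolate alkylation with a masked aldehyde; it sets out from 20 and comes back at 22. Alkylation of the lithium enolate of 20 with 2-(2-bromoethyl)-1,3-dioxolane (LiN(SiMe3)2, THF/DMPU) would give 3-[2-(1,3-dioxolan-2-yl)ethyl]-3-(phenylsulfanyl)oxolan-2-one F14, and dilute HCl in acetone would release 22.

**Step 2.** The most likely failure is insufficient enantiofacial discrimination with the α-branched enal. The fallback moves the stereo-determining event to a ketone reduction; it sets out from 3 and comes back at 5. Allylmagnesium bromide would give the racemic alcohol F15, and Dess–Martin periodinane (buffered) the dienone F16. Corey–Bakshi–Shibata reduction with the (S)-oxazaborolidine and catecholborane at −78 °C, in which the alkenyl group acts as the large substituent, should give (R)-5.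

## Further compounds

F1 | step 6 | (4S,5E)-8-(tert-butyldimethylsilyloxy)-5-methylocta-1,5-dien-4-ol | C=CC[C@H](O)/C(C)=C/CCO[Si](C)(C)C(C)(C)C
F2 | step 6 | (4S,5E)-8-(tert-butyldimethylsilyloxy)-5-methylocta-1,5-dien-4-yl 2-methylhex-5-enoate | C=CCCC(C)C(=O)O[C@@H](CC=C)/C(C)=C/CCO[Si](C)(C)C(C)(C)C
F3 | step 6 | (Z)-trimethylsilyl ketene acetal of F2 (butenyl chain cis to the silyloxy group) | C=CCC/C(C)=C(\O[Si](C)(C)C)O[C@@H](CC=C)/C(C)=C/CCO[Si](C)(C)C(C)(C)C
F4 | step 6 | trimethylsilyl (2S,3R,4E)-2-(but-3-en-1-yl)-3-[2-(tert-butyldimethylsilyloxy)ethyl]-2,4-dimethylocta-4,7-dienoate | C=CCC[C@](C)(C(=O)O[Si](C)(C)C)[C@H](CCO[Si](C)(C)C(C)(C)C)/C(C)=C/CC=C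
F5 | step 6 | (2S,3R,4E)-2-(but-3-en-1-yl)-3-[2-(tert-butyldimethylsilyloxy)ethyl]-2,4-dimethylocta-4,7-dienoic acid | C=CCC[C@](C)(C(=O)O)[C@H](CCO[Si](C)(C)C(C)(C)C)/C(C)=C/CC=C
F6 | step 14 | methyl (2Z)-5-(tert-butyldimethylsilyloxy)-2-{2-[(1R,6S)-6-(tert-butoxycarbonyl)-2,6-dimethylcyclohex-2-en-1-yl]ethyl}pent-2-enoate | CC1=CCC[C@](C)(C(=O)OC(C)(C)C)[C@@H]1CC/C(C(=O)OC)=C/CCO[Si](C)(C)C(C)(C)C
F7 | step 14 | 1-tert-butyl 6-methyl (1S,4aR,5S,6RS,8aR)-5-[2-(tert-butyldimethylsilyloxy)ethyl]-1,4a-dimethyldecahydronaphthalene-1,6-dicarboxylate | C[C@]12CCC[C@](C)(C(=O)OC(C)(C)C)[C@@H]1CCC(C(=O)OC)[C@@H]2CCO[Si](C)(C)C(C)(C)C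
F8 | step 14 | 1-tert-butyl 6-methyl (1S,4aR,5S,6R,8aR)-5-[2-(tert-butyldimethylsilyloxy)ethyl]-1,4a-dimethyldecahydronaphthalene-1,6-dicarboxylate | C[C@]12CCC[C@](C)(C(=O)OC(C)(C)C)[C@@H]1CC[C@@H](C(=O)OC)[C@@H]2CCO[Si](C)(C)C(C)(C)C
F9 | step 14 | 1-tert-butyl 6-methyl (1S,4aR,5S,6R,8aR)-5-(2-hydroxyethyl)-1,4a-dimethyldecahydronaphthalene-1,6-dicarboxylate | C[C@]12CCC[C@](C)(C(=O)OC(C)(C)C)[C@@H]1CC[C@@H](C(=O)OC)[C@@H]2CCO
F10 | step 14 | 1-tert-butyl 6-methyl (1S,4aR,5S,6R,8aR)-5-(2-iodoethyl)-1,4a-dimethyldecahydronaphthalene-1,6-dicarboxylate | C[C@]12CCC[C@](C)(C(=O)OC(C)(C)C)[C@@H]1CC[C@@H](C(=O)OC)[C@@H]2CCI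
F11 | step 13 | methyl bromo[bis(2,2,2-trifluoroethoxy)phosphoryl]acetate | COC(=O)C(Br)P(=O)(OCC(F)(F)F)OCC(F)(F)F
F12 | step 13 | methyl (2E)-2-bromo-5-[2-oxo-3-(phenylsulfanyl)oxolan-3-yl]pent-2-enoate | COC(=O)/C(Br)=C\CCC1(Sc2ccccc2)CCOC1=O
F13 | step 13 | {2-[(1R,6S)-6-(tert-butoxycarbonyl)-2,6-dimethylcyclohex-2-en-1-yl]ethyl}zinc iodide | CC1=CCC[C@](C)(C(=O)OC(C)(C)C)[C@@H]1CC[Zn]I
F14 | step 12 | 3-[2-(1,3-dioxolan-2-yl)ethyl]-3-(phenylsulfanyl)oxolan-2-one | O=C1OCCC1(CCC1OCCO1)Sc1ccccc1
F15 | step 2 | (4RS,5E)-8-(tert-butyldimethylsilyloxy)-5-methylocta-1,5-dien-4-ol | C=CCC(O)/C(C)=C/CCO[Si](C)(C)C(C)(C)C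
F16 | step 2 | (5E)-8-(tert-butyldimethylsilyloxy)-5-methylocta-1,5-dien-4-one | C=CCC(=O)/C(C)=C/CCO[Si](C)(C)C(C)(C)C
A1 | alternative 1 | tert-butyl (5E)-6-methyl-7-oxohept-5-enoate | O=C/C(C)=C/CCCC(=O)OC(C)(C)C
A2 | alternative 1 | (E)-1-(dimethylamino)-3-(tert-butyldimethylsilyloxy)buta-1,3-diene | CN(C)/C=C/C(=C)O[Si](C)(C)C(C)(C)C
A3 | alternative 1 | tert-butyl 4-[(1S,2R)-2-formyl-2-methyl-5-oxocyclohex-3-en-1-yl]butanoate | C[C@]1(C=O)C=CC(=O)C[C@@H]1CCCC(=O)OC(C)(C)C
A4 | alternative 2 | methyl (2S,3E,5E)-7-(tert-butyldimethylsilyloxy)-2-methyl-2-[(4E)-4-methyl-6-oxohex-4-en-1-yl]hepta-3,5-dienoate | O=C/C=C(C)/CCC[C@](C)(C(=O)OC)/C=C/C=C/CO[Si](C)(C)C(C)(C)C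
A5 | alternative 2 | methyl 6-[(tert-butyldimethylsilyloxy)methyl]-5-formyl-1,4a-dimethyl-1,2,3,4,4a,5,6,8a-octahydronaphthalene-1-carboxylate (trans-fused; C4, C5, C9, C10 as in the target, C8 epimeric) | C[C@]12CCC[C@](C)(C(=O)OC)[C@@H]1C=C[C@H](CO[Si](C)(C)C(C)(C)C)[C@@H]2C=O
A6 | alternative 3 | 7-tert-butyl 1-methyl (2Z)-6-[(4E)-1-(tert-butyldimethylsilyloxy)-4-methylhepta-4,6-dien-3-yl]-2-methylhept-2-enedioate (C8, C9 as in the target) | C=C/C=C(C)/[C@@H](CCO[Si](C)(C)C(C)(C)C)[C@H](C(=O)OC(C)(C)C)CC/C=C(/C)C(=O)OC
A7 | alternative 3 | 6-tert-butyl 1-methyl 5-[2-(tert-butyldimethylsilyloxy)ethyl]-1,4a-dimethyl-1,2,4a,5,6,7,8,8a-octahydronaphthalene-1,6-dicarboxylate (trans-fused; all five stereocentres as in the target) | C[C@]12C=CC[C@](C)(C(=O)OC)[C@@H]1CC[C@@H](C(=O)OC(C)(C)C)[C@@H]2CCO[Si](C)(C)C(C)(C)C
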